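A direct plan would condense a 4‑O‑benzyl phloroacetophenone with O‑benzyl 5‑bromoisovanillin to the chalcone A1, close it to the flavanone, shift ring B from C2 to C3 with a hypervalent iodine reagent to the isoflavone A2, iodinate C6, remove the benzyl groups, attach both prenyl groups by a twofold Stille coupling to give the diprenyl isoflavone A3 and, last, reduce C2=C3 enantioselectively.
Its weakest steps would be:
- The final enantioselective transfer hydrogenation of the isoflavone C2=C3 bond: C3 would be set by protonation of an enol under a chiral acid, a mode of induction untested on chromones, in the last step and on a product whose benzylic C3–H next to the ketone epimerises easily.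
- The late twofold Stille prenylation: it needs two halogens carried through the route, an iodination that must choose C6 over C8, excess tin reagent and palladium on a free triphenol, all for two simple C5 groups.
- The benzyl ether stretch (selective mono‑benzylation, methylation/benzylation, BCl3 removal): three operations that build nothing and serve only the late halogen chemistry.

**Retrosynthetic overview**
- The target would come from its tris‑silyl ether 22, which is cut at the C3–C1′ bond between ring C and ring B: racemic 3‑bromochromanone 12 (rings A and C, prenyl at C6) plus arylzinc 21 (ring B, prenyl at C5′).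
- The key step forms this bond by cross‑coupling of two separately prenylated halves, not by an aryl shift within a flavanone, and sets C3, the benzylic centre α to the C4 ketone, in the same operation from a racemate.
- Ring C is closed on ring A alone (C2 added to the acetyl group by a Mannich reaction, then O1–C2 by oxa‑Michael addition) and ring B is joined last; no chalcone, flavanone or isoflavone is passed.
- The C6 prenyl is delivered by a Claisen–Cope shift from the oxygen that becomes O1, so it is para to O1 by construction; the C5′ prenyl comes from the bromine ortho to OMe in 2,4,6‑tribromoanisole.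
- No late reduction sets the stereocentre, no halogen or tin is carried for prenylation, and the only step after the coupling is a buffered desilylation.

Key step: step 9

Assumption (remark on the chemistry): the sense of induction of the nickel/pybox catalyst on a bromide whose α‑carbon lies in a ring cannot be predicted with certainty; the route is written for the ligand antipode that gives (3S), to be fixed in a pilot run, both antipodes being accessible. TBS = tert‑butyldimethylsilyl, TBSO = (tert‑butyldimethylsilyl)oxy, prenyl = 3‑methylbut‑2‑en‑1‑yl.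

**Route**

Step 1
Reactants: 1 2,4,6‑trihydroxyacetophenone
Product: 2 1‑[2,4‑bis(TBSO)‑6‑hydroxyphenyl]ethan‑1‑one
Conditions: TBSCl (2.1 equiv), imidazole, DMF, 0 °C to rt
Reagents that add atoms: tert‑butyldimethylsilyl chloride CC(C)(C)[Si](C)(C)Cl
Why: Silyl ether formation at the 4‑OH and at one of the two equivalent ortho‑OH groups, while the last ortho‑OH is held in a hydrogen bond to the ketone and stays free, which marks the oxygen that will become O1.

Step 2
Reactants: 2 1‑[2,4‑bis(TBSO)‑6‑hydroxyphenyl]ethan‑1‑one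
Product: 3 1‑[2,4‑bis(TBSO)‑6‑(prenyloxy)phenyl]ethan‑1‑one
Conditions: 3‑methylbut‑2‑en‑1‑ol, PPh3, DIAD, THF, 0 °C to rt
Reagents that add atoms: 3‑methylbut‑2‑en‑1‑ol CC(C)=CCO
Why: Mitsunobu etherification, in which the chelated but sufficiently acidic phenol attacks the activated primary allylic alcohol at oxygen under neutral conditions that leave the aryl silyl ethers alone.

Step 3
Reactants: 3 1‑[2,4‑bis(TBSO)‑6‑(prenyloxy)phenyl]ethan‑1‑one
Product: 6 1‑[2,4‑bis(TBSO)‑6‑hydroxy‑3‑prenylphenyl]ethan‑1‑one, via ortho‑dienone 4 (not isolated), via para‑dienone 5 (not isolated)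
Conditions: PhNEt2, 195 °C (sealed tube)
Reagents that add atoms: none
Why: Aromatic Claisen rearrangement followed by Cope rearrangement (para‑Claisen–Cope): the first [3,3] shift can only go to the one free ortho carbon, the crowded 1,1‑dimethylallyl group of dienone 4 should move on by a second [3,3] shift to the para carbon between the two silyloxy groups, and enolisation of 5 leaves a linear prenyl group exactly para to the free phenol oxygen.

Step 4
Reactants: 6 1‑[2,4‑bis(TBSO)‑6‑hydroxy‑3‑prenylphenyl]ethan‑1‑one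
Product: 10 5,7‑bis(TBSO)‑6‑prenyl‑2,3‑dihydro‑4H‑chromen‑4‑one, via Mannich base 7 (not isolated), via ammonium iodide 8 (not isolated), via aryl vinyl ketone 9 (not isolated)
Conditions: LiN(SiMe3)2 (2.2 equiv), THF, −78 °C; Me2N=CH2+ I− (1.2 equiv), −78 to 0 °C; NH4Cl (aq.); then MeI, CH2Cl2, rt; then NaHCO3 (aq.), rt
Reagents that add atoms: N,N‑dimethylmethyleneiminium iodide C=[N+](C)C.[I-]
Why: Mannich reaction of the kinetic dianion with the preformed iminium salt, Hofmann‑type elimination of the quaternised amine to the aryl vinyl ketone 9 and 6‑endo‑trig oxa‑Michael addition of the only free phenol should close ring C, so that O1 is para to the prenyl group by construction.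

Step 5
Reactants: 10 5,7‑bis(TBSO)‑6‑prenyl‑2,3‑dihydro‑4H‑chromen‑4‑one
Product: 12 rac‑3‑bromo‑5,7‑bis(TBSO)‑6‑prenyl‑2,3‑dihydro‑4H‑chromen‑4‑one, via trimethylsilyl enol ether 11 (not isolated)
Conditions: TMSOTf, Et3N, CH2Cl2, 0 °C; NaHCO3 wash, solvent exchange; then NBS (1.05 equiv), THF, −78 °C
Reagents that add atoms: N‑bromosuccinimide O=C1CCC(=O)N1Br
Why: α‑Bromination of a ketone through its silyl enol ether, which at −78 °C should react with NBS far faster than the prenyl alkene or C8 of the electron‑rich ring and, being non‑basic and freed of amine, cannot remove HBr from the product; the racemate is what the key step needs.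

Step 6
Reactants: 13 1,3,5‑tribromo‑2‑methoxybenzene (2,4,6‑tribromoanisole)
Product: 15 1,5‑dibromo‑2‑methoxy‑3‑prenylbenzene, via aryllithium 14 (not isolated)
Conditions: n‑BuLi (1.0 equiv), Et2O, −78 °C; then CuBr·SMe2 (10 mol%), prenyl bromide, −78 to 0 °C
Reagents that add atoms: 1‑bromo‑3‑methylbut‑2‑ene BrCC=C(C)C
Why: Bromine–lithium exchange, fastest at a bromine ortho to OMe because the oxygen coordinates and stabilises the aryllithium, followed by copper‑catalysed SN2 allylation, which should give the linear prenyl group since attack at the disubstituted terminus is hindered.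

Step 7
Reactants: 15 1,5‑dibromo‑2‑methoxy‑3‑prenylbenzene
Product: 18 5‑bromo‑2‑methoxy‑3‑prenylphenol, via aryllithium 16 (not isolated), via dimethyl arylboronate 17 (not isolated)
Conditions: n‑BuLi (1.05 equiv), Et2O, −78 °C; B(OMe)3, −78 °C to rt; then H2O2 (30% aq.), NaOH (aq.), 0 °C
Reagents that add atoms: hydrogen peroxide OO
Why: Second ortho‑selective bromine–lithium exchange (the remaining bromine beside OMe before the para bromine), borylation and oxidative C–B to C–O conversion with basic hydrogen peroxide, which does not epoxidise an unactivated alkene and leaves the aryl bromide for step 9.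

Step 8
Reactants: 18 5‑bromo‑2‑methoxy‑3‑prenylphenol
Product: 19 (5‑bromo‑2‑methoxy‑3‑prenylphenoxy)(tert‑butyl)dimethylsilane
Conditions: TBSCl, imidazole, DMF, rt
Reagents that add atoms: tert‑butyldimethylsilyl chloride CC(C)(C)[Si](C)(C)Cl
Why: Silyl ether formation at the phenol, needed so that the arylmagnesium and arylzinc reagents of step 9 can be generated, and chosen to match the silyl ethers of ring A for a single final deprotection.

Step 9
Reactants: 12 rac‑3‑bromo‑5,7‑bis(TBSO)‑6‑prenyl‑2,3‑dihydro‑4H‑chromen‑4‑one; 19 (5‑bromo‑2‑methoxy‑3‑prenylphenoxy)(tert‑butyl)dimethylsilane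
Product: 22 (3S)‑5,7‑bis(TBSO)‑3‑[3‑(TBSO)‑4‑methoxy‑5‑prenylphenyl]‑6‑prenyl‑2,3‑dihydro‑4H‑chromen‑4‑one, via arylmagnesium bromide 20 (not isolated), via arylzinc iodide 21 (not isolated)
Conditions: 19 (1.3 equiv), Mg, THF, 40 °C; ZnI2, THF, 0 °C; then 12, NiCl2·glyme (5 mol%), 2,6‑bis(cis‑4,5‑diphenyl‑4,5‑dihydro‑1,3‑oxazol‑2‑yl)pyridine (6.5 mol%, the enantiomer that gives 3S), glyme/THF, −30 °C
Reagents that add atoms: none
Why: Proposed new method: after transmetalation from zinc, an aryl complex of monovalent nickel would abstract bromine from either enantiomer of 12 to give the planar C3 radical α to the C4 ketone, which recombines with the aryl complex of divalent nickel inside the pybox pocket, and reductive elimination from trivalent nickel forms the C3–C1′ bond, so both enantiomers of the bromide converge on one product. The closest known reaction type is the nickel/pybox‑catalysed stereoconvergent Negishi arylation of racemic open‑chain α‑bromo aryl ketones with arylzinc iodides at −30 °C, which gives tertiary α‑aryl ketones without racemisation; the extension is that the α‑carbon here lies in ring C. No ring is closed; the step joins the ring A/C half to ring B. The new stereocentre C3 is controlled by the chiral ligand alone (catalyst control), with the antipode chosen for 3S. The step needs enantioconvergence, no loss of HBr or of the ring oxygen toward a chromone or a ring‑opened enone, and no epimerisation of the product: the weakly basic arylzinc at −30 °C should not enolise the ketone, the C2–O1 bond cannot become syn‑coplanar with a C3–Ni bond inside the six‑membered ring, and the silyl ethers and both trisubstituted alkenes are inert to the radical and to the organozinc.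

Step 10
Reactants: 22 (3S)‑5,7‑bis(TBSO)‑3‑[3‑(TBSO)‑4‑methoxy‑5‑prenylphenyl]‑6‑prenyl‑2,3‑dihydro‑4H‑chromen‑4‑one
Product: 23 (3S)‑5,7‑dihydroxy‑3‑[3‑hydroxy‑4‑methoxy‑5‑(3‑methylbut‑2‑en‑1‑yl)phenyl]‑6‑(3‑methylbut‑2‑en‑1‑yl)‑2,3‑dihydro‑4H‑chromen‑4‑one
Conditions: HF·pyridine, pyridine, THF, 0 °C
Reagents that add atoms: none
Why: Fluoride cleavage of the three aryl silyl ethers under pyridine‑buffered, weakly acidic conditions at 0 °C, which should neither enolise the α‑aryl ketone (C3 stays S) nor protonate the prenyl alkenes.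

**Compound list**
1 | 2,4,6‑trihydroxyacetophenone | CC(=O)c1c(O)cc(O)cc1O | starting material
2 | 1‑[2,4‑bis(TBSO)‑6‑hydroxyphenyl]ethan‑1‑one | CC(=O)c1c(O)cc(O[Si](C)(C)C(C)(C)C)cc1O[Si](C)(C)C(C)(C)C | intermediate
3 | 1‑[2,4‑bis(TBSO)‑6‑(prenyloxy)phenyl]ethan‑1‑one | CC(=O)c1c(OCC=C(C)C)cc(O[Si](C)(C)C(C)(C)C)cc1O[Si](C)(C)C(C)(C)C | intermediate
4 | 2‑acetyl‑3,5‑bis(TBSO)‑6‑(2‑methylbut‑3‑en‑2‑yl)cyclohexa‑2,4‑dien‑1‑one, racemic (not isolated) | CC(=O)C1=C(O[Si](C)(C)C(C)(C)C)C=C(O[Si](C)(C)C(C)(C)C)C(C(C)(C)C=C)C1=O | intermediate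
5 | 2‑acetyl‑3,5‑bis(TBSO)‑4‑prenylcyclohexa‑2,5‑dien‑1‑one, racemic (not isolated) | CC(=O)C1=C(O[Si](C)(C)C(C)(C)C)C(CC=C(C)C)C(O[Si](C)(C)C(C)(C)C)=CC1=O | intermediate
6 | 1‑[2,4‑bis(TBSO)‑6‑hydroxy‑3‑prenylphenyl]ethan‑1‑one | CC(=O)c1c(O)cc(O[Si](C)(C)C(C)(C)C)c(CC=C(C)C)c1O[Si](C)(C)C(C)(C)C | intermediate
7 | 1‑[2,4‑bis(TBSO)‑6‑hydroxy‑3‑prenylphenyl]‑3‑(dimethylamino)propan‑1‑one (not isolated) | CN(C)CCC(=O)c1c(O)cc(O[Si](C)(C)C(C)(C)C)c(CC=C(C)C)c1O[Si](C)(C)C(C)(C)C | intermediate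
8 | 3‑[2,4‑bis(TBSO)‑6‑hydroxy‑3‑prenylphenyl]‑N,N,N‑trimethyl‑3‑oxopropan‑1‑aminium iodide (not isolated) | C[N+](C)(C)CCC(=O)c1c(O)cc(O[Si](C)(C)C(C)(C)C)c(CC=C(C)C)c1O[Si](C)(C)C(C)(C)C.[I-] | intermediate
9 | 1‑[2,4‑bis(TBSO)‑6‑hydroxy‑3‑prenylphenyl]prop‑2‑en‑1‑one (not isolated) | C=CC(=O)c1c(O)cc(O[Si](C)(C)C(C)(C)C)c(CC=C(C)C)c1O[Si](C)(C)C(C)(C)C | intermediate
10 | 5,7‑bis(TBSO)‑6‑prenyl‑2,3‑dihydro‑4H‑chromen‑4‑one | O=C1CCOc2cc(O[Si](C)(C)C(C)(C)C)c(CC=C(C)C)c(O[Si](C)(C)C(C)(C)C)c12 | intermediate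
11 | {[5,7‑bis(TBSO)‑6‑prenyl‑2H‑chromen‑4‑yl]oxy}trimethylsilane (not isolated) | C[Si](C)(C)OC1=CCOc2cc(O[Si](C)(C)C(C)(C)C)c(CC=C(C)C)c(O[Si](C)(C)C(C)(C)C)c12 | intermediate
12 | rac‑3‑bromo‑5,7‑bis(TBSO)‑6‑prenyl‑2,3‑dihydro‑4H‑chromen‑4‑one | O=C1C(Br)COc2cc(O[Si](C)(C)C(C)(C)C)c(CC=C(C)C)c(O[Si](C)(C)C(C)(C)C)c12 | intermediate
13 | 1,3,5‑tribromo‑2‑methoxybenzene | COc1c(Br)cc(Br)cc1Br | starting material
14 | (3,5‑dibromo‑2‑methoxyphenyl)lithium (not isolated) | [Li]c1cc(Br)cc(Br)c1OC | intermediate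
15 | 1,5‑dibromo‑2‑methoxy‑3‑prenylbenzene | COc1c(Br)cc(Br)cc1CC=C(C)C | intermediate
16 | (5‑bromo‑2‑methoxy‑3‑prenylphenyl)lithium (not isolated) | [Li]c1cc(Br)cc(CC=C(C)C)c1OC | intermediate
17 | dimethyl (5‑bromo‑2‑methoxy‑3‑prenylphenyl)boronate (not isolated) | COB(OC)c1cc(Br)cc(CC=C(C)C)c1OC | intermediate
18 | 5‑bromo‑2‑methoxy‑3‑prenylphenol | COc1c(O)cc(Br)cc1CC=C(C)C | intermediate
19 | (5‑bromo‑2‑methoxy‑3‑prenylphenoxy)(tert‑butyl)dimethylsilane | COc1c(O[Si](C)(C)C(C)(C)C)cc(Br)cc1CC=C(C)C | intermediate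
20 | [3‑(TBSO)‑4‑methoxy‑5‑prenylphenyl]magnesium bromide (not isolated) | Br[Mg]c1cc(O[Si](C)(C)C(C)(C)C)c(OC)c(CC=C(C)C)c1 | intermediate
21 | [3‑(TBSO)‑4‑methoxy‑5‑prenylphenyl]zinc iodide (not isolated) | I[Zn]c1cc(O[Si](C)(C)C(C)(C)C)c(OC)c(CC=C(C)C)c1 | intermediate
22 | (3S)‑5,7‑bis(TBSO)‑3‑[3‑(TBSO)‑4‑methoxy‑5‑prenylphenyl]‑6‑prenyl‑2,3‑dihydro‑4H‑chromen‑4‑one | COc1c(O[Si](C)(C)C(C)(C)C)cc([C@H]2COc3cc(O[Si](C)(C)C(C)(C)C)c(CC=C(C)C)c(O[Si](C)(C)C(C)(C)C)c3C2=O)cc1CC=C(C)C | intermediate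
23 | (3S)‑5,7‑dihydroxy‑3‑[3‑hydroxy‑4‑methoxy‑5‑(3‑methylbut‑2‑en‑1‑yl)phenyl]‑6‑(3‑methylbut‑2‑en‑1‑yl)‑2,3‑dihydro‑4H‑chromen‑4‑one | COc1c(O)cc([C@H]2COc3cc(O)c(CC=C(C)C)c(O)c3C2=O)cc1CC=C(C)C | target

**Step count and risk**
Total: 10 steps. Longest linear sequence: 7 steps (steps 1 to 5, 9 and 10); the ring B branch has 3 steps (6 to 8).

Steps most likely to fail:

Step 9. The nickel catalyst might discriminate the faces of the ring‑held C3 radical poorly (low enantiomeric excess), or elimination toward the chromone might outrun the coupling. The fallback sets out from 10 and 19 and comes back at 22, using known chemistry. Ketone 10 would be α‑arylated with 19 (Pd(dba)2, P(t‑Bu)3, LiN(SiMe3)2, toluene) to the racemic isoflavanone F1. F1 would be reduced by Noyori transfer hydrogenation with dynamic kinetic resolution (RuCl[(S,S)‑TsDPEN](p‑cymene), HCO2H/Et3N, the base racemising C3 as the reduction proceeds; catalyst antipode by analogy with chroman‑4‑one) to the cis alcohol F2. F2 would be oxidised back to the ketone with Dess–Martin periodinane buffered with NaHCO3 at 0 °C to give 22.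

Step 3. The ortho‑dienone might enolise before the Cope shift, leaving the allyl group at the ortho carbon in its branched form, or silyl groups might be lost or migrate at 195 °C. The fallback sets out from 1 and comes back at 10; it moves the prenyl transfer to an ortho‑Claisen rearrangement from O5 after ring C is closed. Compound 1 would be silylated at the 4‑OH only to give F3, and ring C closed by the sequence of step 4 to the chromanone F4. The chelated 5‑OH would be etherified with 2‑methylbut‑3‑yn‑2‑yl trifluoroacetate (CuCl2 catalyst, DBU, MeCN) to F5, and the alkyne semi‑hydrogenated (H2, Pd/CaCO3 poisoned with Pb(OAc)2, quinoline) to the 1,1‑dimethylallyl ether F6. Heating F6 (xylene, 130 °C) would give the 6‑prenyl phenol F7, since C6 is the only free ortho carbon. TBSOTf and 2,6‑lutidine would then give 10.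

Step 4. In the dianion a silyl group might migrate from the ortho oxygen to the enolate oxygen, the phenol might be methylated during quaternisation, or the aryl vinyl ketone might oligomerise before it cyclises. The fallback sets out from 6 and comes back at 10; it brings in C2 at the formate oxidation level. Compound 6 would be condensed with Me2NCH(OMe)2 (toluene, 80 °C) to the enaminone F8, cyclised on silica gel or with pyridinium p‑toluenesulfonate to the chromone F9, and reduced in the 1,4‑sense with LiBH(s‑Bu)3 (THF, −78 °C) to 10.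

**Further compounds**
F1 | step 9 | rac‑5,7‑bis(TBSO)‑3‑[3‑(TBSO)‑4‑methoxy‑5‑prenylphenyl]‑6‑prenyl‑2,3‑dihydro‑4H‑chromen‑4‑one | COc1c(O[Si](C)(C)C(C)(C)C)cc(C2COc3cc(O[Si](C)(C)C(C)(C)C)c(CC=C(C)C)c(O[Si](C)(C)C(C)(C)C)c3C2=O)cc1CC=C(C)C
F2 | step 9 | (3S,4S)‑5,7‑bis(TBSO)‑3‑[3‑(TBSO)‑4‑methoxy‑5‑prenylphenyl]‑6‑prenyl‑3,4‑dihydro‑2H‑chromen‑4‑ol (cis) | COc1c(O[Si](C)(C)C(C)(C)C)cc([C@H]2COc3cc(O[Si](C)(C)C(C)(C)C)c(CC=C(C)C)c(O[Si](C)(C)C(C)(C)C)c3[C@H]2O)cc1CC=C(C)C
F3 | step 3 | 1‑[4‑(TBSO)‑2,6‑dihydroxyphenyl]ethan‑1‑one | CC(=O)c1c(O)cc(O[Si](C)(C)C(C)(C)C)cc1O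
F4 | step 3 | 5‑hydroxy‑7‑(TBSO)‑2,3‑dihydro‑4H‑chromen‑4‑one | O=C1CCOc2cc(O[Si](C)(C)C(C)(C)C)cc(O)c12
F5 | step 3 | 7‑(TBSO)‑5‑[(2‑methylbut‑3‑yn‑2‑yl)oxy]‑2,3‑dihydro‑4H‑chromen‑4‑one | O=C1CCOc2cc(O[Si](C)(C)C(C)(C)C)cc(OC(C)(C)C#C)c12
F6 | step 3 | 7‑(TBSO)‑5‑[(2‑methylbut‑3‑en‑2‑yl)oxy]‑2,3‑dihydro‑4H‑chromen‑4‑one | O=C1CCOc2cc(O[Si](C)(C)C(C)(C)C)cc(OC(C)(C)C=C)c12
F7 | step 3 | 5‑hydroxy‑6‑prenyl‑7‑(TBSO)‑2,3‑dihydro‑4H‑chromen‑4‑one | O=C1CCOc2cc(O[Si](C)(C)C(C)(C)C)c(CC=C(C)C)c(O)c12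
F8 | step 4 | (E)‑1‑[2,4‑bis(TBSO)‑6‑hydroxy‑3‑prenylphenyl]‑3‑(dimethylamino)prop‑2‑en‑1‑one | CN(C)/C=C/C(=O)c1c(O)cc(O[Si](C)(C)C(C)(C)C)c(CC=C(C)C)c1O[Si](C)(C)C(C)(C)C
F9 | step 4 | 5,7‑bis(TBSO)‑6‑prenyl‑4H‑chromen‑4‑one | O=c1ccoc2cc(O[Si](C)(C)C(C)(C)C)c(CC=C(C)C)c(O[Si](C)(C)C(C)(C)C)c12
A1 | direct plan | (E)‑1‑[4‑(benzyloxy)‑2,6‑dihydroxyphenyl]‑3‑[3‑(benzyloxy)‑5‑bromo‑4‑methoxyphenyl]prop‑2‑en‑1‑one | COc1c(OCc2ccccc2)cc(/C=C/C(=O)c2c(O)cc(OCc3ccccc3)cc2O)cc1Br
A2 | direct plan | 7‑(benzyloxy)‑3‑[3‑(benzyloxy)‑5‑bromo‑4‑methoxyphenyl]‑5‑hydroxy‑4H‑chromen‑4‑one | COc1c(OCc2ccccc2)cc(-c2coc3cc(OCc4ccccc4)cc(O)c3c2=O)cc1Br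
A3 | direct plan | 5,7‑dihydroxy‑3‑[3‑hydroxy‑4‑methoxy‑5‑(3‑methylbut‑2‑en‑1‑yl)phenyl]‑6‑(3‑methylbut‑2‑en‑1‑yl)‑4H‑chromen‑4‑one | COc1c(O)cc(-c2coc3cc(O)c(CC=C(C)C)c(O)c3c2=O)cc1CC=C(C)C
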